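**Numbering used.** Ring A: C1 carries the ester carbonyl C7, C2 OMe, C3 CH2OH, C4 OMe, C5 H, C6 CH3. Ring B (primed): C1' CO2H, C2' OH, C3' CH3, C4' O-acyl, C5' H, C6' CH3. Compound numbers are those of the steps and of the compound list.

## Analysis of the target

The target is a depside: two pentasubstituted benzene rings joined by one aryl ester bond, C7(=O)–O4'. It has no stereocentre, so the whole task is one of regiochemistry and functional-group order. Ring A is a 2,4-dimethoxy-6-methylbenzoate with a hydroxymethyl group at C3; ring B is 2,4-dihydroxy-3,6-dimethylbenzoic acid acylated at O4'. Three groups are sensitive. The aryl ester does not survive hydroxide or alkoxide, so no other ester can be saponified once it exists. The ring B salicylic acid is an electron-rich β-resorcylic acid that loses CO2 when heated. The benzylic alcohol at C3, flanked by two methoxy groups, ionizes readily in acid. The real difficulty is C3: on a finished 2,4-dioxygenated arene C3 and C5 are both activated and compete for any one-carbon electrophile. The route rests on the fact that C3 lies between the oxygenated carbons C2 and C4. If ring A is built at the cyclohexane-1,3-dione oxidation level, C3 is the methylene between two carbonyls and the only ring carbon that can condense with a formyl equivalent. C1 is also doubly activated there, but it is a methine and cannot give an aminomethylidene derivative. The ring A carboxyl group is di-ortho-substituted, so the ester bond to ring B must be made through a strongly activated acyl derivative and the acid must be unmasked without saponification.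

## Retrosynthetic reasoning

**16 to 15.** The C3 hydroxymethyl group is traced back to a C3 formyl group. This is placed last because the 2,4-dimethoxybenzylic alcohol would not survive the acid needed to unmask the ring B carboxyl group, whereas the aldehyde does. The forward step has to reduce one hindered aryl aldehyde in the presence of an aryl ester and a free salicylic acid.

**15 to 14.** The ring B carboxylic acid is masked as a tert-butyl ester. Acidolysis needs neither base nor nucleophile, so the C7–O4' ester is not endangered; a methyl ester could not be removed without cutting that bond first.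

**14 to 9 and 12 (through 13).** The C7–O4' bond is the only bond between the rings, and cutting it gives two benzenoid halves of similar size. The forward reaction has to acylate O4' and not O2' with a di-ortho-substituted acid. O2' is hydrogen-bonded to the neighbouring ester carbonyl and boxed in by C1' and C3', so the free, more acidic 4'-hydroxyl reacts; the acid is activated as chloride 13.

**12 to 11 to 10.** Ring B is available complete as methyl ester 10. Only the ester alkyl group has to be exchanged, through acid 11, because a methyl ester cannot be removed at the end.

**9 to 8 to 7.** Acid 9 comes from tert-butyl ester 8 by acidolysis, which avoids saponifying a di-ortho-substituted benzoate. Both methyl ethers are introduced together on resorcinol 7, since the target needs no distinction between O2 and O4.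

**7 to 5 (through 6) to 4.** The aromatic ring is traced back to a cyclohexane-1,3-dione by adding two hydrogens across C1/C6. At that level the C3–CHO bond is cut: in dione 4 the carbon between the two carbonyls is the single site for aminomethylenation, which gives the masked aldehyde 5. Dehydrogenation of 5 gives 6, whose hydrolysis releases the formyl group of 7.

**4 to 1 and 2 (through 3).** Ring A is cut at C1–C6 and C3–C4. This divides it into an acetoacetate piece (C7, C1, C2, C3) and a crotonate piece (C4, C5, C6 and its methyl), both commodity esters. The ketone and ester carbonyls become the 1,3-dioxygenation, the crotonate β-methyl becomes the C6 methyl, and the acetoacetate ester becomes C7. The forward reaction is a conjugate addition followed by an intramolecular Claisen condensation in one flask.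

## Alternatives that were turned down

**Alternative 1:** Ring B is disconnected at C1'–C2' and C5'–C6' by a retro-Alder–Rickert operation. In the forward sense the silyloxy cyclohexadienyl ester A2, which already carries the ring A acyl group on an enol oxygen, is heated with the alkynoate A3. The Diels–Alder adduct, a bicyclo[2.2.2]octadiene, then extrudes its saturated two-carbon bridge to give the fully substituted ring B of A1.
- For: both donor oxygens of A2 direct the same diene terminus to the β-carbon of A3, so the regiochemistry is reinforced. The silyl, triisopropylsilyl and allyl groups of A1 come off without hydrolysis, and no hindered phenol has to be acylated.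
- Against: the ring-forming step is spent on ring B, the half that can be bought as 10. Ring A, with the unsolved C3 problem, must still be made by other means and carried as a silyl ether. An internal alkynoate and a tetrasubstituted diene need high temperature, where 1,5-hydrogen shifts and silyl or acyl migration in A2 can scramble the diene. Three protecting groups remain to be removed.
- Comparison: it is equal or better on the mildness of the endgame. The chosen route instead puts its ring construction where the regiochemical problem lies and takes ring B from the shelf, in fewer steps.

**Alternative 2:** Ring A is disconnected at C1–C2, C2–C3 and C4–C5 (Danheiser benzannulation). Irradiation of the diazo ketone A5, which is already an ester of protected ring B, gives a vinylketene by Wolff rearrangement. On heating, the methoxyalkyne A6 adds [2+2], and the cyclobutenone opens and recloses by 6π electrocyclization to the phenol A4.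
- For: every substituent of ring A is fixed by the connectivity of two acyclic partners. C3 arrives at the alcohol oxidation level, and the ester bond exists before ring A does. On regiochemical certainty at C3 and on the absence of a redox adjustment this alternative is stronger.
- Against: ring B is carried through diazo ketone formation, photolysis and thermolysis, so convergence is poor. A5 needs several steps of its own. The annulation delivers O2 as a free phenol and O4 as a methyl ether, a distinction the target does not need and that costs an extra methylation of a chelated, hindered phenol. The final hydrogenolysis of two benzyl groups takes place next to an electron-rich benzylic C–O bond.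
- Comparison: the chosen route is shorter, uses no diazo compound or photochemistry, and introduces ring B late.

**Alternative 3:** The C1–C7 and C7–O4' bonds are cut together. The aryl iodide A8 would come from the symmetric aldehyde A9, whose two open ring positions are equivalent. A8, carbon monoxide A10 and the ring B phenol 12 would be joined by a palladium catalyst with a wide-bite-angle diphosphine and a tertiary amine: oxidative addition, CO insertion and capture of the aroyl palladium species by the phenol give A7, which is identical with 14.
- For: this is the shortest path to 14, and it removes the C3/C5 problem by symmetry. On step count it is stronger than the chosen route, and the endgame (14 to 15 to 16) is the same.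
- Against: the aroyl palladium intermediate is flanked by a methoxy and a methyl group, and it must be intercepted by a hindered, weakly nucleophilic phenol. Capture is therefore slow, and decarbonylation and hydrodehalogenation can compete. The free 2'-hydroxyl and the formyl group can bind the metal, and a toxic gas has to be handled.
- Comparison: the chosen route forms the same ester bond through an acyl chloride, which ionizes towards an acylium ion stabilized by the 2- and 4-methoxy groups, a mode of acylation well established for di-ortho-substituted benzoic acids. It gets the carboxyl carbon from a commodity acetoacetate, and no step depends on a catalytic reaction at a doubly ortho-substituted centre.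

Key step: step 1

## Route

Remark: the target is achiral. Intermediates 3, 4 and 5 are racemic and their stereocentres disappear at step 3; commercial 2 is taken as the E isomer.

**Step 1**
Reactants: 1 tert-butyl 3-oxobutanoate (tert-butyl acetoacetate); 2 ethyl (2E)-but-2-enoate (ethyl crotonate)
Product: 4 racemic tert-butyl trans-6-methyl-2,4-dioxocyclohexane-1-carboxylate, via Michael adduct keto diester 3 (not isolated)
Conditions: KOtBu (1.1 equiv), tBuOH, reflux; then 1 M HCl, 0 °C
Reagents that add atoms: none
Why: KOtBu deprotonates 1 at its doubly activated methylene, and this enolate adds 1,4 to the β-carbon of 2 (C1–C6 bond) to give 3; proton transfer then exposes the enolate of the acetyl methyl group, which attacks the ethyl ester carbonyl and expels ethoxide (C3–C4 bond). The closest known reaction type is the alkoxide-mediated Michael–Dieckmann annulation of acetoacetic esters with crotonic esters to dihydroorsellinates. The ring closes in the 6-exo-trig mode; every other enolate/carbonyl pairing in 3 would give a four-membered ring. The sequence is driven by deprotonation of the product at C3 to the delocalized dione enolate, which is why a full equivalent of base is used. C6 is set without control in the Michael step, and C1 remains epimerizable as a β-keto ester carbon, so it equilibrates to place the ester trans to the C6 methyl group, both equatorial; the product is racemic and both centres are erased in step 3. The step needs chemoselectivity between the two esters: the bulk of the tert-butyl group, and tert-butoxide in tert-butanol as the only alkoxide present in quantity, keep the tert-butyl ester intact while the ethyl ester is consumed. Cold, dilute acid in the work-up avoids loss of the tert-butyl group and decarboxylation of the β-keto ester.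

**Step 2**
Reactants: 4 racemic tert-butyl trans-6-methyl-2,4-dioxocyclohexane-1-carboxylate
Product: 5 racemic tert-butyl trans-3-[(dimethylamino)methylidene]-6-methyl-2,4-dioxocyclohexane-1-carboxylate
Conditions: Me2NCH(OMe)2 (1.3 equiv), toluene, rt to 50 °C
Reagents that add atoms: N,N-dimethylformamide dimethyl acetal, COC(OC)N(C)C
Why: Aminomethylenation of an active methylene compound with an amide acetal: the dione enol attacks the methoxy iminium ion through C3 and two molecules of methanol are lost to give the push–pull enaminone. C3 is the only methylene between two carbonyls; C1 is a methine and cannot form the alkylidene, and C5 is activated by one carbonyl only.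

**Step 3**
Reactants: 5 racemic tert-butyl trans-3-[(dimethylamino)methylidene]-6-methyl-2,4-dioxocyclohexane-1-carboxylate
Product: 7 tert-butyl 3-formyl-2,4-dihydroxy-6-methylbenzoate, via aromatized aminomethylidene dienone 6 (not isolated)
Conditions: DDQ (1.1 equiv), 1,4-dioxane, 60–80 °C; then NaOAc, AcOH, H2O, rt
Reagents that add atoms: water, O
Why: Quinone dehydrogenation of a cyclohexane-1,3-dione to a resorcinol: DDQ takes hydride from the tertiary C6–H of the enol form, where the cation is stabilized through the enol and the amino group, and loss of the acidic C1 proton gives 6, which is the neutral form of an aryl iminium phenolate. 6 is the same kind of species as a Vilsmeier intermediate and hydrolyses in buffered water to the salicylaldehyde 7; both stereocentres are removed here.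

**Step 4**
Reactants: 7 tert-butyl 3-formyl-2,4-dihydroxy-6-methylbenzoate
Product: 8 tert-butyl 3-formyl-2,4-dimethoxy-6-methylbenzoate
Conditions: MeI (5 equiv), K2CO3 (4 equiv), DMF, 45 °C
Reagents that add atoms: iodomethane, CI
Why: Williamson ether synthesis on both phenols; the 4-hydroxyl reacts first, and the chelated 2-hydroxyl between the ester and formyl groups follows in the dipolar solvent with excess reagent. The tert-butyl ester and the aldehyde, which has no α-hydrogen, are inert to carbonate.

**Step 5**
Reactants: 8 tert-butyl 3-formyl-2,4-dimethoxy-6-methylbenzoate
Product: 9 3-formyl-2,4-dimethoxy-6-methylbenzoic acid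
Conditions: TFA/CH2Cl2 (1:4), 0 °C to rt
Reagents that add atoms: none
Why: Acidolysis of a tert-butyl ester by alkyl–oxygen cleavage, which is not slowed by the two ortho substituents that would hinder saponification. The formyl group lowers the electron density of the ring enough to suppress protodecarboxylation at room temperature.

**Step 6**
Reactants: 10 methyl 2,4-dihydroxy-3,6-dimethylbenzoate
Product: 11 2,4-dihydroxy-3,6-dimethylbenzoic acid
Conditions: KOH (8 equiv), DMSO/H2O (4:1), 60 °C, N2; then 2 M HCl, 0 °C
Reagents that add atoms: potassium hydroxide, [K+].[OH-]
Why: Saponification; poorly solvated hydroxide in aqueous DMSO attacks the hindered, phenoxide-deactivated ester at moderate temperature. The acid is set free only in the cold, because it is the free acid and not its salt that decarboxylates on warming.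

**Step 7**
Reactants: 11 2,4-dihydroxy-3,6-dimethylbenzoic acid
Product: 12 tert-butyl 2,4-dihydroxy-3,6-dimethylbenzoate
Conditions: Cl3CC(=NH)OtBu (2 equiv), CH2Cl2/cyclohexane, rt
Reagents that add atoms: tert-butyl 2,2,2-trichloroacetimidate, CC(C)(C)OC(=N)C(Cl)(Cl)Cl
Why: Esterification by O-alkylation with a trichloroacetimidate: only the carboxylic acid is acidic enough to protonate the imidate, and the carboxylate collapses with the tert-butyl cation in the ion pair. Crowding at the carboxyl carbon is irrelevant, and the phenols stay free without added Lewis acid.

**Step 8**
Reactants: 9 3-formyl-2,4-dimethoxy-6-methylbenzoic acid; 12 tert-butyl 2,4-dihydroxy-3,6-dimethylbenzoate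
Product: 14 tert-butyl 4-[(3-formyl-2,4-dimethoxy-6-methylbenzoyl)oxy]-2-hydroxy-3,6-dimethylbenzoate, via acid chloride 13 (not isolated)
Conditions: (COCl)2 (1.3 equiv), DMF (cat.), CH2Cl2, 0 °C to rt, concentrate; then 12, Et3N (2.5 equiv), DMAP (0.2 equiv), CH2Cl2, 0 °C to rt
Reagents that add atoms: none
Why: Acylation of a phenol by an aroyl chloride; the 2- and 4-methoxy groups of 13 assist ionization towards an acylium ion, the usual way in which di-ortho-substituted aroyl chlorides transfer their acyl group. Only the 4-hydroxyl of 12 reacts, because the 2-hydroxyl is hydrogen-bonded to the ester carbonyl and flanked by C1' and C3'.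

**Step 9**
Reactants: 14 tert-butyl 4-[(3-formyl-2,4-dimethoxy-6-methylbenzoyl)oxy]-2-hydroxy-3,6-dimethylbenzoate
Product: 15 4-[(3-formyl-2,4-dimethoxy-6-methylbenzoyl)oxy]-2-hydroxy-3,6-dimethylbenzoic acid
Conditions: TFA/CH2Cl2 (1:3), 0 °C to rt
Reagents that add atoms: none
Why: Acidolysis of the tert-butyl salicylate; the aryl ester and the aldehyde are stable to anhydrous acid, and no silane scavenger is added because it would reduce the aldehyde. The step is placed before the reduction because the benzylic alcohol of 16 would ionize in this medium.

**Step 10**
Reactants: 15 4-[(3-formyl-2,4-dimethoxy-6-methylbenzoyl)oxy]-2-hydroxy-3,6-dimethylbenzoic acid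
Product: 16 2-hydroxy-4-{[3-(hydroxymethyl)-2,4-dimethoxy-6-methylbenzoyl]oxy}-3,6-dimethylbenzoic acid (target)
Conditions: NaBH4 (3 equiv), THF/EtOH (4:1), 0 °C; then aq. citric acid to pH 4, 0 °C
Reagents that add atoms: none
Why: Chemoselective borohydride reduction of an aryl aldehyde; the carboxylate formed in the flask is inert, and the aryl ester is shielded by the 2-methoxy and 6-methyl groups of ring A. The mild, cold acidic quench avoids ionization of the new benzylic alcohol.

## Compound list

1 | tert-butyl 3-oxobutanoate | CC(=O)CC(=O)OC(C)(C)C | starting material
2 | ethyl (2E)-but-2-enoate | C/C=C/C(=O)OCC | starting material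
3 | 1-tert-butyl 5-ethyl 2-acetyl-3-methylpentanedioate (Michael adduct, racemic mixture of diastereomers, not isolated) | CCOC(=O)CC(C)C(C(C)=O)C(=O)OC(C)(C)C | intermediate
4 | racemic tert-butyl trans-6-methyl-2,4-dioxocyclohexane-1-carboxylate (drawn as 1S,6R) | C[C@@H]1CC(=O)CC(=O)[C@H]1C(=O)OC(C)(C)C | intermediate
5 | racemic tert-butyl trans-3-[(dimethylamino)methylidene]-6-methyl-2,4-dioxocyclohexane-1-carboxylate (exocyclic C=C geometry not fixed) | C[C@@H]1CC(=O)C(=CN(C)C)C(=O)[C@H]1C(=O)OC(C)(C)C | intermediate
6 | tert-butyl 3-[(dimethylamino)methylidene]-4-hydroxy-6-methyl-2-oxocyclohexa-1(6),4-diene-1-carboxylate (neutral form of the aryl iminium phenolate, not isolated) | CN(C)C=C1C(=O)C(C(=O)OC(C)(C)C)=C(C)C=C1O | intermediate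
7 | tert-butyl 3-formyl-2,4-dihydroxy-6-methylbenzoate | Cc1cc(O)c(C=O)c(O)c1C(=O)OC(C)(C)C | intermediate
8 | tert-butyl 3-formyl-2,4-dimethoxy-6-methylbenzoate | COc1cc(C)c(C(=O)OC(C)(C)C)c(OC)c1C=O | intermediate
9 | 3-formyl-2,4-dimethoxy-6-methylbenzoic acid | COc1cc(C)c(C(=O)O)c(OC)c1C=O | intermediate
10 | methyl 2,4-dihydroxy-3,6-dimethylbenzoate | COC(=O)c1c(C)cc(O)c(C)c1O | starting material
11 | 2,4-dihydroxy-3,6-dimethylbenzoic acid | Cc1cc(O)c(C)c(O)c1C(=O)O | intermediate
12 | tert-butyl 2,4-dihydroxy-3,6-dimethylbenzoate | Cc1cc(O)c(C)c(O)c1C(=O)OC(C)(C)C | intermediate
13 | 3-formyl-2,4-dimethoxy-6-methylbenzoyl chloride (not isolated) | COc1cc(C)c(C(Cl)=O)c(OC)c1C=O | intermediate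
14 | tert-butyl 4-[(3-formyl-2,4-dimethoxy-6-methylbenzoyl)oxy]-2-hydroxy-3,6-dimethylbenzoate | COc1cc(C)c(C(=O)Oc2cc(C)c(C(=O)OC(C)(C)C)c(O)c2C)c(OC)c1C=O | intermediate
15 | 4-[(3-formyl-2,4-dimethoxy-6-methylbenzoyl)oxy]-2-hydroxy-3,6-dimethylbenzoic acid | COc1cc(C)c(C(=O)Oc2cc(C)c(C(=O)O)c(O)c2C)c(OC)c1C=O | intermediate
16 | 2-hydroxy-4-{[3-(hydroxymethyl)-2,4-dimethoxy-6-methylbenzoyl]oxy}-3,6-dimethylbenzoic acid | COc1cc(C)c(C(=O)Oc2cc(C)c(C(=O)O)c(O)c2C)c(OC)c1CO | target

## Step count and least certain steps

Total: 10 steps. Longest linear sequence: 8 steps (1 to 5, then 8 to 10); ring B is prepared in steps 6 and 7.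

**Step 1 (key step).** The conjugate addition may reverse, or the tert-butyl β-keto ester may be transesterified by the released ethoxide or decarboxylated during acidification, so that the ring closes incompletely or loses C7. Fallback, from 1 and 2 back to 4: the two events are separated. The Michael addition is run with a catalytic amount of DBU without solvent and the adduct 3 is isolated. 3 is then cyclized with KOtBu in THF at 0 °C to room temperature, where no alcohol solvent and no heating are involved.

**Step 3.** Hydride abstraction from the electron-poor enaminone may be slow, and forcing it may lead to oxidation at the C6 methyl group or to loss of the tert-butyl group by the acidic hydroquinone. Fallback, from 5 back to 7: 5 is deprotonated at C1 with NaH in THF and selenenylated with PhSeCl to give the racemic selenide tert-butyl 3-[(dimethylamino)methylidene]-6-methyl-2,4-dioxo-1-(phenylselanyl)cyclohexane-1-carboxylate F1. The electrophile enters anti to the C6 methyl group, so selenium is cis to the C6 hydrogen. Oxidation with H2O2 and pyridine in CH2Cl2 at 0 °C then gives syn elimination of the selenoxide across C1–C6. Tautomerization leads to 6, and the same buffered hydrolysis gives 7.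

**Step 8.** Acyl transfer from the doubly ortho-substituted chloride to the hindered phenol may be slow, the chlorinating agent may attack the formyl group, or some acylation may occur at O2'. Fallback, from 9 and 11 back to 15: acid 11 is alkylated with benzyl bromide and KHCO3 in DMF to benzyl 2,4-dihydroxy-3,6-dimethylbenzoate F2, which tolerates acid. 9 and F2 are condensed with trifluoroacetic anhydride in toluene through the mixed anhydride to give benzyl 4-[(3-formyl-2,4-dimethoxy-6-methylbenzoyl)oxy]-2-hydroxy-3,6-dimethylbenzoate F3. Hydrogenolysis (H2, 1 atm, Pd/C, ethyl acetate, stopped after one equivalent) gives 15 without the acid treatment of step 9.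

**Step 10.** The hindered aldehyde may reduce slowly, so that longer exposure to alkoxide and borohydride opens the aryl ester, or the product may ionize at the benzylic position during acidification. Fallback, from 11 and 13 back to 16: 11 is alkylated with allyl bromide and KHCO3 in DMF to prop-2-en-1-yl 2,4-dihydroxy-3,6-dimethylbenzoate F4. Acylation with 13 as in step 8 gives the allyl ester aldehyde F5. NaBH4 reduces this neutral substrate to prop-2-en-1-yl 2-hydroxy-4-{[3-(hydroxymethyl)-2,4-dimethoxy-6-methylbenzoyl]oxy}-3,6-dimethylbenzoate F6. Zerovalent palladium, Pd(PPh3)4, with PhSO2Na in THF/MeOH then removes the allyl group under neutral conditions to give 16, so that neither a free acid is reduced nor an acid treatment is needed.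

**Step 6.** Hydrolysis of the chelated, di-ortho-substituted ester may need more heat than the product tolerates, leading to loss of CO2. Fallback, from 10 back to 11: the methyl group is removed by alkyl–oxygen cleavage with BBr3 in CH2Cl2 at −78 °C to room temperature, followed by cold aqueous work-up. This takes place well below the temperature of decarboxylation and makes no new compound.

## Further compounds

F0 | step 1 | none | none
F1 | step 3 | racemic tert-butyl 3-[(dimethylamino)methylidene]-6-methyl-2,4-dioxo-1-(phenylselanyl)cyclohexane-1-carboxylate (selenium trans to the C6 methyl group) | C[C@@H]1CC(=O)C(=CN(C)C)C(=O)[C@]1([Se]c2ccccc2)C(=O)OC(C)(C)C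
F2 | step 8 | benzyl 2,4-dihydroxy-3,6-dimethylbenzoate | Cc1cc(O)c(C)c(O)c1C(=O)OCc1ccccc1
F3 | step 8 | benzyl 4-[(3-formyl-2,4-dimethoxy-6-methylbenzoyl)oxy]-2-hydroxy-3,6-dimethylbenzoate | COc1cc(C)c(C(=O)Oc2cc(C)c(C(=O)OCc3ccccc3)c(O)c2C)c(OC)c1C=O
F4 | step 10 | prop-2-en-1-yl 2,4-dihydroxy-3,6-dimethylbenzoate | Cc1cc(O)c(C)c(O)c1C(=O)OCC=C
F5 | step 10 | prop-2-en-1-yl 4-[(3-formyl-2,4-dimethoxy-6-methylbenzoyl)oxy]-2-hydroxy-3,6-dimethylbenzoate | COc1cc(C)c(C(=O)Oc2cc(C)c(C(=O)OCC=C)c(O)c2C)c(OC)c1C=O
F6 | step 10 | prop-2-en-1-yl 2-hydroxy-4-{[3-(hydroxymethyl)-2,4-dimethoxy-6-methylbenzoyl]oxy}-3,6-dimethylbenzoate | COc1cc(C)c(C(=O)Oc2cc(C)c(C(=O)OCC=C)c(O)c2C)c(OC)c1CO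
F0 | step 6 | none | none
A1 | alternative 1 | prop-2-en-1-yl 2-[(tert-butyldimethylsilyl)oxy]-4-[(2,4-dimethoxy-6-methyl-3-{[(triisopropylsilyl)oxy]methyl}benzoyl)oxy]-3,6-dimethylbenzoate | C=CCOC(=O)c1c(C)cc(OC(=O)c2c(C)cc(OC)c(CO[Si](C(C)C)(C(C)C)C(C)C)c2OC)c(C)c1O[Si](C)(C)C(C)(C)C
A2 | alternative 1 | 5-[(tert-butyldimethylsilyl)oxy]-6-methylcyclohexa-1,5-dien-1-yl 2,4-dimethoxy-6-methyl-3-{[(triisopropylsilyl)oxy]methyl}benzoate | COc1cc(C)c(C(=O)OC2=CCCC(O[Si](C)(C)C(C)(C)C)=C2C)c(OC)c1CO[Si](C(C)C)(C(C)C)C(C)C
A3 | alternative 1 | prop-2-en-1-yl but-2-ynoate | CC#CC(=O)OCC=C
A4 | alternative 2 | benzyl 2-(benzyloxy)-4-[(2-hydroxy-4-methoxy-6-methyl-3-{[(triisopropylsilyl)oxy]methyl}benzoyl)oxy]-3,6-dimethylbenzoate | COc1cc(C)c(C(=O)Oc2cc(C)c(C(=O)OCc3ccccc3)c(OCc3ccccc3)c2C)c(O)c1CO[Si](C(C)C)(C(C)C)C(C)C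
A5 | alternative 2 | benzyl 2-(benzyloxy)-4-{[(2E)-5-diazo-3-methyl-4-oxopent-2-enoyl]oxy}-3,6-dimethylbenzoate | [N-]=[N+]=CC(=O)/C(C)=C/C(=O)Oc1cc(C)c(C(=O)OCc2ccccc2)c(OCc2ccccc2)c1C
A6 | alternative 2 | [(3-methoxyprop-2-yn-1-yl)oxy]tri(propan-2-yl)silane | COC#CCO[Si](C(C)C)(C(C)C)C(C)C
A7 | alternative 3 | tert-butyl 4-[(3-formyl-2,4-dimethoxy-6-methylbenzoyl)oxy]-2-hydroxy-3,6-dimethylbenzoate (identical with 14) | COc1cc(C)c(C(=O)Oc2cc(C)c(C(=O)OC(C)(C)C)c(O)c2C)c(OC)c1C=O
A8 | alternative 3 | 3-iodo-2,6-dimethoxy-4-methylbenzaldehyde | COc1cc(C)c(I)c(OC)c1C=O
A9 | alternative 3 | 2,6-dimethoxy-4-methylbenzaldehyde | COc1cc(C)cc(OC)c1C=O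
A10 | alternative 3 | carbon monoxide | [C-]#[O+]
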